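Count time on J, not on Q, in these flasks. J sheds G to give X, Q catches X as Q.X, and J also drifts slowly to Z.

| flask | J | Q | time | remark |
|---|---|---|---|---|
| maple | 20 mM (fed, over 20 min) | 40.0 mM | 25 min | all else is in the flask from the start; the feed brings no volume worth counting |
| oak | 20 mM | 40.0 mM (fed, over 20 min) | 25 min | all else is in the flask from the start; the feed brings no volume worth counting |
| elm | 20 mM | 40.0 mM | 25 min | everything together at the start |

    J ⇌ X + G (K1 = 2.5 × 10⁻⁴ M, k1 = 0.068 min⁻¹)
    Q + X → Q.X (k2 = 1900 L mol⁻¹ min⁻¹)
    J → Z (k3 = 4.9 × 10⁻⁴ min⁻¹)

- which flask leads in amount of Q.X, in percent of the J charged ("all alike" within 1.5 percentage points) (maple / oak / elm / all alike)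
- how much Q.X is there at the end, in percent of the J charged: maple
- how much Q.X is there at the end, in percent of the J charged: oak
- how much Q.X is there at the end, in percent of the J charged: elm

At the charged amount of Q, X has a capture half-life of 0.547 s, yet I expect J to be still standing in elm after 25 min, and these two look as if they cannot go together. They do go together because Q acts on X and not on J, and X comes out of J on the release time 14.7 min, the reciprocal of the forward constant of the first step and the mean wait of a J before it lets go, far longer than the capture. With Q as charged, as in elm, release is therefore the rate-limiting step.

In elm, with J there from the start, the released share is 81.7%, leaving 18.3% unreleased. In maple, each J has just the time that remains after it arrives, and averaging over the feed gives 61.1%. Oak has the release clock of elm, and its Q arrives at 2.00 mM min⁻¹ against a first release of 1.36 mM min⁻¹, so I put oak just under elm. I count each release as a capture, so these figures lean high.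

The forecast names elm as leader, with 59% for maple, 78% for oak and 79.5% for elm, holding that “maple loses a great deal because its J arrives late”. The simulation gives 59.7% for maple, 78.0% for oak and 79.7% for elm, so elm leads.

In maple at 15.7 min, X falls back at 0.025 of the rate at which it goes on, and at 25.0 min its capture half-life is 0.78 s, while 40% of the J is still there. Elm stands 2 percentage points under my released share and maple 1.4 points under it.

Take maple's neighbour with 80 mM of J. The release time carries over unchanged, so the released share 61.1%, with each release counted as a capture, would be 48.9 mM, more than the 40.0 mM of Q. Q, at 0.500 equiv, is the limiting reagent and caps Q.X at 50.0% of the J. The computed flask ends at 48.1%, with 3.8% of its Q left.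

The constants were drawn at random within sensible limits; the result is computed.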